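## Analysis of the target

CNP0319766.1 is a cembranolide. Cembrane numbering is used throughout: ring carbons C1–C14, C15–C17 on C1 (C16 is the lactone carbonyl, C17 the methyl on C15), C18 on C4, C19 on C8, C20 on C12. The 14-membered carbocycle is bridged from C1 to C3 by a δ-lactone (C1–C2–C3–O–C16–C15). It also carries a trans trisubstituted 11,12-epoxide, an exocyclic C8=C19 methylene, a tertiary alcohol at C4 and a secondary allylic hydroperoxide at C7.

The seven stereocentres are 1R,3R,4S,7R,11S,12S,15S. On the lactone the C14 chain (on C1) and the C4 group (on C3) are cis and the C17 methyl is trans to the C14 chain, which is the all-equatorial, thermodynamically preferred arrangement. O3 and O4 are anti. The epoxide pair and C7 are remote from this cluster and cannot be relayed from it.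

The hydroperoxide is destroyed by phosphines, hydrides, low-valent metals and base (Kornblum–DeLaMare), the epoxide by acid, and the lactone by hard nucleophiles, so the hydroperoxide has to come last. The hard points are three separate stereochemical domains, closure of the 14-membered ring, and C3, which sits next to a quaternary carbon whose two carbon substituents (C18 methyl, C5 methylene) differ little.

The strategy rests on one feature: C3 carries the lactone oxygen and lies δ to the C16 carbonyl through C2, C1 and C15. That is the retron of γ-attack of an ester dienolate on a C3 aldehyde followed by lactonisation.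

## Retrosynthetic reasoning

**C7–O bond (37 ⇐ 36 ⇐ 35 ⇐ 31 + 33).** The hydroperoxide is unveiled last. The C7–O bond is cut as an SN2 displacement of the (7S)-mesylate 34, made from alcohol 31, by the anion of the protected hydroperoxide 33. Substitution puts oxygen on C7 only, whereas an ene oxygenation of a C7=C8 alkene would have three allylic positions to choose from. The forward reaction must invert cleanly at a secondary allylic carbon. The C4 oxygen stays silylated until the end, because a free C4 hydroxyl would close a tetrahydrofuran onto C7.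

**C7 configuration (31 ⇐ 30 ⇐ 29).** A macrocyclic carbonyl addition cannot be trusted to set C7. Both epimers of 29 are therefore oxidised to enone 30 and the (7S)-carbinol is set by reagent control.

**C7–C8 bond (29 ⇐ 27).** This is the only ring bond flanked by functionality on both sides (carbinol and 1,1-disubstituted alkene), the retron of an alkenylmetal addition to an aldehyde. All other ring bonds join unfunctionalised CH2 groups or touch the epoxide. A Nozaki–Hiyama–Kishi closure tolerates lactone, epoxide and silyl ether and delivers the C8=C19 methylene directly.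

**C7 aldehyde, C15–C17 and C1–H (27 ⇐ 25 ⇐ 23 ⇐ 21).** The aldehyde is carried as a prenyl alkene and released by oxidative cleavage. The C17 methyl is removed as an enolate alkylation and the C1 hydrogen as a conjugate reduction of the 5,6-dihydropyran-2-one 21. Both new centres are relayed from C3 across the six-membered lactone: hydride enters anti to the C3 substituent, and the methyl enters anti to the C1 chain.

**C2–C3 and O–C16 (21 ⇐ 5 + 19, key step).** Cutting C2–C3 and the lactone C–O bond divides the molecule into two terpenoid halves of similar size. Aldehyde 5 is non-enolisable and carries C4; silyl dienolate 19 carries the epoxide and the alkenyl iodide. Two design points were settled here.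

- Lactonisation needs C2 and C16 cis on the new C1=C15 bond. A conventional Lewis-acid-activated addition through an open transition state would leave the C1–C15 bond free to react s-trans and give the (2E)-hydroxy ester, which cannot close. The dienolate is therefore activated as a monovalent copper dienolate (CuF·Tol-BINAP), which holds both partners on one metal and lactonises as part of its turnover. This also keeps strong Lewis acids away from the epoxide.
- The enolate oxygen substituents are ethyl and trimethylsilyl. A bis-silyl ketene acetal would need a saponification and a silyl ester, and the alkoxide is expelled on ring closure in either case.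

**Dienolate partner (19 ⇐ 17 ⇐ 16 ⇐ 14 + 15).** Kinetic γ-deprotonation of a 3-methyl-2-enoate removes the proton syn to the ester, so only the (2E)-ester 17 gives the C2 dienolate. The (2E)-geometry is set by Horner–Wadsworth–Emmons olefination of methyl ketone 14 with 15. The epoxide is introduced on 16 by Shi epoxidation, because the isolated trisubstituted C11=C12 alkene is the only electron-rich alkene present.

**Ketone 14 (⇐ 10 + 11; 10 ⇐ 8 + 9; 8 ⇐ 7 ⇐ 6).** The pattern ketone–CH2–CH2–C(CH3)=CH is the retron of a ketone Claisen rearrangement of the 2-methylallylic alcohol 10 with 11. This forms C13–C14 and fixes the (E)-C11=C12 geometry in one step. The alkenyl iodide is made first, on the small alkyne 6, where hydrogen iodide can be used before any epoxide exists.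

**Aldehyde 5 (⇐ 3 ⇐ 2 ⇐ 1).** C4 comes from (S)-linalool 1. Its vinyl group is a latent formyl group, reached by hydroxyl-directed epoxidation (the vinyl group is otherwise the less reactive alkene), silylation and periodic acid cleavage.

**Reagent 33 (⇐ 32).** The hydroperoxy ketal is obtained by ozonolysis of 32 in methanol.

## Alternatives that were turned down

**Alternative 1:** The C5–C6 bond is cut. A 16-membered allyl enol carbonate A1 (C4 enol oxygen tied through a carbonate to C6) would be ionised by Pd(PPh3)4; decarboxylation and collapse of the enolate/π-allyl pair through C5 onto C6 would give the 14-membered C4 ketone A2.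
- For: the ring closes by C–C bond formation within an ion pair, under neutral conditions, probably more efficiently than a chromium-mediated closure. The (E)-C7=C8 alkene it leaves would allow a single photo-oxygenation to finish C7, shorter than the five operations used here. On those two points it is stronger.
- Against: the enol carbonate must be formed regioselectively on the methyl side of a ketone that has a more acidic α-alkoxy C3–H. A2 still lacks the C18 methyl (addition to a macrocyclic ketone), the lactone, and any relay for C1 and C15, which would have to be built acyclically. The final ene reaction must choose between hydrogens on C6, C9 and C19 and between two faces.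
- The chosen route places the C7 oxygen by C–C bond construction and sets C1 and C15 from C3.

**Alternative 2:** This is a stereochemical rather than a skeletal disconnection. A farnesane-type triene diol A3 with two allylic alcohol termini would be epoxidised at both ends with Ti(OiPr)4, L-(+)-diethyl tartrate and tert-butyl hydroperoxide to give bis-epoxy diol A4 (3S,4S,11S,12S), leaving C7=C8.
- For: four stereocentres from one catalytic step with inexpensive reagents, and the double epoxidation raises the enantiomeric purity. This is stronger than the present sourcing of C4 from linalool and of C11/C12 from an L-fructose-derived ketone.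
- Against: A4 solves none of the ring construction. C1–C2, C13–C14, the lactone, the macrocycle, C1, C15 and C7 all remain. Both termini are hydroxymethyl epoxides that must be differentiated although nearly identical, and both need C–C bond formation next to an epoxide. The C3–C4 epoxide must be opened with inversion by the carboxyl oxygen.
- The chosen route gives up some stereochemical economy and gains a direct build of the C2–C3 bond with the lactone.

**Alternative 3:** The C1–C15 bond is cut across a preformed macrocycle. A bromoacetal A5 on the C3 oxygen would give a C15 radical with Bu3SnH, which adds 6-exo to C1 of a ring C1=C14 alkene to form the bicyclic lactol acetal A6.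
- For: C1 and C15 are set in one step (here two), under neutral conditions that spare epoxide and silyl ether, and no late macrocyclisation is needed.
- Against: the difficulty is moved into A5, a 14-membered ring with a positionally defined C1=C14 alkene and a C3 carbinol, whose synthesis is open. The 6-exo closure onto a 1,2-disubstituted alkene is slow against reduction and hydrogen transfer, and the C15 configuration depends on macrocycle conformation. The acetal must still be hydrolysed (acid, with the epoxide present) and oxidised, and C7 again depends on an ene reaction.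
- The chosen route forms the lactone at the right oxidation level and sets C1 and C15 on a simple six-membered ring.

Key step: step 11

## Remarks

- (S)-(+)-Linalool is assumed to be available in high enantiomeric purity.
- Tol-BINAP in step 11 is used as the matched enantiomer, to be identified by comparing the two antipodes; the substrate's own bias already favours the required face.

## Route

Step 1
Reactants: 1 (S)-(+)-linalool
Product: 2 (3S)-1,2-epoxy-3,7-dimethyloct-6-en-3-ol (both C2 epimers)
Conditions: VO(acac)2 (2 mol %), t-BuOOH (1.2 equiv, decane), toluene, 0 °C → rt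
Reagents that add atoms: tert-butyl hydroperoxide, CC(C)(C)OO
Why: Hydroxyl-directed vanadium-catalysed epoxidation delivers oxygen to the allylic vinyl group faster than to the remote trisubstituted alkene; the new epoxide centre is destroyed in step 3 and the carbinol centre (C4 of the target) is untouched.

Step 2
Reactants: 2 (3S)-1,2-epoxy-3,7-dimethyloct-6-en-3-ol
Product: 3 triethyl{[(3S)-1,2-epoxy-3,7-dimethyloct-6-en-3-yl]oxy}silane
Conditions: Et3SiOTf, 2,6-lutidine, CH2Cl2, −78 → 0 °C
Reagents that add atoms: triethylsilyl trifluoromethanesulfonate, CC[Si](CC)(CC)OS(=O)(=O)C(F)(F)F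
Why: Silyl triflate with lutidine is the standard silylation of a hindered tertiary alcohol; the ether prevents a 1,2,3-triol (which periodate would cut on both sides) and later enforces non-chelated addition to the aldehyde.

Step 3
Reactants: 3 triethyl{[(3S)-1,2-epoxy-3,7-dimethyloct-6-en-3-yl]oxy}silane
Product: 5 (2S)-2,6-dimethyl-2-(triethylsilyloxy)hept-5-enal, via vicinal diol 4 (not isolated)
Conditions: H5IO6, THF/H2O, 0 °C → rt
Reagents that add atoms: none
Why: Periodic acid hydrolyses the terminal epoxide at its CH2 terminus and cleaves the glycol in the same flask (epoxide-to-aldehyde degradation), so the aldehyde oxygen is the former epoxide oxygen; the quaternary α-carbon cannot epimerise.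

Step 4
Reactants: 6 pent-4-yn-1-ol
Product: 7 4-iodopent-4-en-1-ol
Conditions: NaI, Me3SiCl, H2O, MeCN, rt
Reagents that add atoms: sodium iodide, [Na+].[I-]
Why: Hydrogen iodide generated in the flask adds to the terminal alkyne in the Markovnikov sense (alkyne hydroiodination) to give the 2-iodo-1-alkene; any O-silyl group is lost on aqueous work-up.

Step 5
Reactants: 7 4-iodopent-4-en-1-ol
Product: 8 4-iodopent-4-enal
Conditions: Dess–Martin periodinane, NaHCO3, CH2Cl2, 0 °C → rt
Reagents that add atoms: none
Why: Buffered Dess–Martin oxidation of the primary alcohol leaves the alkenyl iodide alone; the aldehyde is used at once.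

Step 6
Reactants: 8 4-iodopent-4-enal; 9 isopropenylmagnesium bromide
Product: 10 rac-6-iodo-2-methylhepta-1,6-dien-3-ol
Conditions: THF, −78 → −20 °C; aq. NH4Cl
Reagents that add atoms: none
Why: Grignard 1,2-addition to the aldehyde is fast at low temperature, where iodine–magnesium exchange does not compete; the carbinol centre is left racemic because it is erased in step 7.

Step 7
Reactants: 10 rac-6-iodo-2-methylhepta-1,6-dien-3-ol; 11 2-methoxypropene
Product: 14 (5E)-9-iodo-5-methyldeca-5,9-dien-2-one, via mixed ketal 12 (not isolated), via allyl isopropenyl ether 13 (not isolated)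
Conditions: 2-methoxypropene (excess), EtCO2H (cat.), xylenes, 135 °C, sealed tube
Reagents that add atoms: none
Why: Saucy–Marbet (ketone) Claisen rearrangement: acid-catalysed exchange and loss of methanol give the allyl isopropenyl ether, whose chair [3,3] shift with the iodobutenyl chain equatorial forms C13–C14 and the (E)-C11=C12 bond.

Step 8
Reactants: 14 (5E)-9-iodo-5-methyldeca-5,9-dien-2-one; 15 triethyl phosphonoacetate
Product: 16 ethyl (2E,6E)-10-iodo-3,6-dimethylundeca-2,6,10-trienoate
Conditions: NaH, THF, 0 → 50 °C; chromatographic removal of the minor (2Z)-isomer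
Reagents that add atoms: none
Why: Horner–Wadsworth–Emmons olefination of the methyl ketone is expected to favour the (2E)-ester; the (2Z)-isomer is removed because only the (2E)-geometry places the C2 methyl syn to the ester for step 10.

Step 9
Reactants: 16 ethyl (2E,6E)-10-iodo-3,6-dimethylundeca-2,6,10-trienoate
Product: 17 ethyl (2E)-5-[(2S,3S)-3-(3-iodobut-3-en-1-yl)-2-methyloxiran-2-yl]-3-methylpent-2-enoate
Conditions: L-fructose-derived Shi ketone (30 mol %), KHSO5 (as Oxone), K2CO3, Bu4NHSO4, MeCN/dimethoxymethane/aq. buffer (pH 10.5), 0 °C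
Reagents that add atoms: potassium peroxymonosulfate, [K+].[O-]S(=O)(=O)OO
Why: Shi epoxidation: the chiral dioxirane attacks only the electron-rich trisubstituted C11=C12 alkene (enoate and iodoalkene are deactivated) through the spiro transition state; the D-fructose ketone gives (R,R)-epoxides from (E)-trisubstituted alkenes of this pattern, so its L-antipode should give the (11S,12S)-epoxide.

Step 10
Reactants: 17 ethyl (2E)-5-[(2S,3S)-3-(3-iodobut-3-en-1-yl)-2-methyloxiran-2-yl]-3-methylpent-2-enoate
Product: 19 1-ethoxy-3-{2-[(2S,3S)-3-(3-iodobut-3-en-1-yl)-2-methyloxiran-2-yl]ethyl}-1-(trimethylsilyloxy)buta-1,3-diene, via lithium dienolate 18 (not isolated)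
Conditions: LiN(i-Pr)2 (1.1 equiv), THF, −78 °C; Me3SiCl, −78 → 0 °C; pentane, filtration, used crude
Reagents that add atoms: chlorotrimethylsilane, C[Si](C)(C)Cl
Why: Kinetic γ-deprotonation of the (2E)-enoate removes a proton from the methyl group syn to the ester carbonyl (C2), and O-silylation of the extended enolate gives the silyl dienolate; at −78 °C the epoxide and the alkenyl iodide are not attacked.

Step 11
Reactants: 5 (2S)-2,6-dimethyl-2-(triethylsilyloxy)hept-5-enal; 19 1-ethoxy-3-{2-[(2S,3S)-3-(3-iodobut-3-en-1-yl)-2-methyloxiran-2-yl]ethyl}-1-(trimethylsilyloxy)buta-1,3-diene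
Product: 21 (6R)-4-{2-[(2S,3S)-3-(3-iodobut-3-en-1-yl)-2-methyloxiran-2-yl]ethyl}-6-[(2S)-6-methyl-2-(triethylsilyloxy)hept-5-en-2-yl]-5,6-dihydro-2H-pyran-2-one, via copper aldolate 20 (not isolated)
Conditions: Cu(OTf)2 (10 mol %), Tol-BINAP (11 mol %, matched enantiomer), Bu4N[Ph3SiF2] (20 mol %), THF, −78 → 0 °C
Reagents that add atoms: none
Why: Fluoride and the copper salt convert the silyl dienolate into a monovalent copper dienolate carrying Tol-BINAP, which adds through its γ-carbon C2 to the aldehyde carbon C3; the closest known reaction type is the CuF·Tol-BINAP-catalysed vinylogous Mukaiyama aldol of silyl dienolates that gives 5,6-dihydropyran-2-ones directly. Because dienolate oxygen and aldehyde oxygen are held on the same copper centre, the dienolate should react in its s-cis form, so the new C1=C15 bond carries C2 and C16 cis. The copper alkoxide on C3 then closes the lactone by 6-exo-trig acyl substitution at C16, expelling copper ethoxide, which desilylates the next dienolate and releases EtOSiMe3. C3 is set by attack on the Re face of the aldehyde: with the C4–OSi bond anti to the incoming carbon (Felkin–Anh, and equally Cornforth), the nucleophile passes the C18 methyl and not the C5 methylene, giving the 3R,4S (anti) pair, and the chiral bisphosphine is chosen to add to this modest bias. γ- over α-attack is secured by the copper dienolate and by the C1 substituent, which crowds C15. The closed arrangement is essential, since an open transition state would allow the s-trans rotamer and a (2E)-hydroxy ester that cannot lactonise. No strong Lewis acid is present, so the trisubstituted epoxide, the alkenyl iodide and the tertiary silyl ether should survive, and the aldehyde cannot enolise.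

Step 12
Reactants: 21 the 5,6-dihydropyran-2-one of step 11
Product: 23 (4R,6R)-4-{2-[(2S,3S)-3-(3-iodobut-3-en-1-yl)-2-methyloxiran-2-yl]ethyl}-6-[(2S)-6-methyl-2-(triethylsilyloxy)hept-5-en-2-yl]oxan-2-one, via copper enolate 22 (not isolated)
Conditions: Cu(OAc)2·H2O (5 mol %), 1,2-bis(diphenylphosphino)benzene (5 mol %), (EtO)2MeSiH, t-BuOH, toluene, rt
Reagents that add atoms: none
Why: CuH-catalysed conjugate reduction of the unsaturated δ-lactone: hydride adds to C1 on the face opposite the bulky C3 substituent (axial attack on the half-chair), so the C14 chain ends cis to it (1R), and t-BuOH protonates the copper enolate; isolated alkenes and the epoxide are not substrates, and the alkenyl iodide is expected to be tolerated at room temperature.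

Step 13
Reactants: 23 the saturated lactone of step 12
Product: 25 (3S,4R,6R)-4-{2-[(2S,3S)-3-(3-iodobut-3-en-1-yl)-2-methyloxiran-2-yl]ethyl}-3-methyl-6-[(2S)-6-methyl-2-(triethylsilyloxy)hept-5-en-2-yl]oxan-2-one, via lithium enolate 24 (not isolated)
Conditions: LiN(SiMe3)2 (1.15 equiv), THF, −78 °C; MeI, −78 → −40 °C
Reagents that add atoms: iodomethane, CI
Why: Lactone enolate alkylation: iodomethane approaches C15 anti to the neighbouring C1 substituent, giving the trans-C1/C15 (15S), all-equatorial lactone, which is also the thermodynamically preferred epimer.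

Step 14
Reactants: 25 the methylated lactone of step 13
Product: 27 (4S)-4-[(2R,4R,5S)-4-{2-[(2S,3S)-3-(3-iodobut-3-en-1-yl)-2-methyloxiran-2-yl]ethyl}-5-methyl-6-oxooxan-2-yl]-4-(triethylsilyloxy)pentanal, via vicinal diol 26 (not isolated)
Conditions: OsO4 (2 mol %), NaIO4 (4 equiv), 2,6-lutidine, dioxane/H2O, rt
Reagents that add atoms: osmium tetroxide, O=[Os](=O)(=O)=O; sodium periodate, [Na+].[O-]I(=O)(=O)=O
Why: Lemieux–Johnson cleavage: the electron-rich trisubstituted alkene is dihydroxylated much faster than the iodine-deactivated 1,1-disubstituted alkene, and periodate cuts the diol to the C7 aldehyde and acetone; lutidine keeps the medium neutral for the epoxide.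

Step 15
Reactants: 27 the seco-aldehyde of step 14
Product: 29 (1R,3R,4S,11S,12S,15S)-11,12-epoxy-7-hydroxy-4-(triethylsilyloxy)cembr-8(19)-en-16,3-olide (C7 epimers), via alkenylchromium species 28 (not isolated)
Conditions: CrCl2 (10 equiv), NiCl2 (1 mol % of the CrCl2), DMSO/THF, rt, syringe-pump addition to 2 mM
Reagents that add atoms: none
Why: Nozaki–Hiyama–Kishi reaction: nickel inserts into the C8–I bond, transmetalation gives a trivalent alkenylchromium that adds only to the aldehyde, closing the 14-membered ring through C7–C8 and creating the C8=C19 methylene; lactone, epoxide and silyl ether are tolerated, and the C7 configuration is corrected in steps 16 and 17.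

Step 16
Reactants: 29 the macrocyclic allylic alcohol of step 15
Product: 30 (1R,3R,4S,11S,12S,15S)-11,12-epoxy-7-oxo-4-(triethylsilyloxy)cembr-8(19)-en-16,3-olide
Conditions: Dess–Martin periodinane, NaHCO3, CH2Cl2, 0 °C → rt
Reagents that add atoms: none
Why: Dess–Martin oxidation converts both C7 epimers into one α-methylene ketone under buffered, non-basic conditions.

Step 17
Reactants: 30 the macrocyclic enone of step 16
Product: 31 (1R,3R,4S,7S,11S,12S,15S)-11,12-epoxy-7-hydroxy-4-(triethylsilyloxy)cembr-8(19)-en-16,3-olide
Conditions: (R)-2-methyl-CBS-oxazaborolidine (1 equiv), catecholborane, toluene, −78 °C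
Reagents that add atoms: none
Why: Corey–Bakshi–Shibata reduction: the oxazaborolidine binds the carbonyl lone pair anti to the larger, sp2-branched C8 side and delivers hydride 1,2 to give the (7S)-carbinol needed for invertive substitution; the low temperature suppresses conjugate reduction and hydroboration.

Step 18
Reactants: 32 2,3-dimethylbut-2-ene
Product: 33 2-methoxyprop-2-yl hydroperoxide
Conditions: O3, MeOH/CH2Cl2, −78 °C; kept and used as a solution
Reagents that add atoms: ozone, [O-][O+]=O; methanol, CO
Why: Ozonolysis in methanol: the carbonyl oxide released from the primary ozonide is trapped by methanol to give the hydroperoxy ketal, a known protected form of hydrogen peroxide, together with acetone.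

Step 19
Reactants: 31 the (7S)-alcohol of step 17; 33 2-methoxyprop-2-yl hydroperoxide
Product: 35 (1R,3R,4S,7R,11S,12S,15S)-11,12-epoxy-7-[(2-methoxypropan-2-yl)peroxy]-4-(triethylsilyloxy)cembr-8(19)-en-16,3-olide, via allylic mesylate 34 (not isolated)
Conditions: (MeSO2)2O, i-Pr2NEt, CH2Cl2, −40 °C; then 33 (3 equiv), CsOH·H2O (2.5 equiv), DMF, 0 °C → rt
Reagents that add atoms: none
Why: SN2 displacement of a secondary sulfonate by a peroxide anion: the caesium salt of 33 is a weakly basic α-effect nucleophile that attacks C7 from the rear and inverts 7S to 7R; the anhydride avoids chloride, and the C4 oxygen stays silylated so that it cannot cyclise onto C7.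

Step 20
Reactants: 35 the peroxy ketal of step 19
Product: 36 (1R,3R,4S,7R,11S,12S,15S)-11,12-epoxy-7-hydroperoxy-4-(triethylsilyloxy)cembr-8(19)-en-16,3-olide
Conditions: pyridinium p-toluenesulfonate (cat.), MeOH, 0 °C
Reagents that add atoms: none
Why: Acid-catalysed transketalisation of the monoperoxy ketal with methanol frees the hydroperoxide under conditions that should be too mild to open the trisubstituted epoxide or cleave the tertiary silyl ether.

Step 21
Reactants: 36 the silylated hydroperoxide of step 20
Product: 37 (1R,3R,4S,7R,11S,12S,15S)-11,12-epoxy-7-hydroperoxy-4-hydroxycembr-8(19)-en-16,3-olide (CNP0319766.1)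
Conditions: HF·pyridine, pyridine, THF, 0 °C → rt
Reagents that add atoms: none
Why: Pyridine-buffered HF desilylation frees the C4 tertiary alcohol without strong base (no Kornblum–DeLaMare loss of the hydroperoxide) and without strong acid (epoxide retained), giving the target.

## Compound list

1 | (S)-(+)-linalool | C=C[C@@](C)(O)CCC=C(C)C | starting material
2 | (3S)-1,2-epoxy-3,7-dimethyloct-6-en-3-ol (C2 epimers) | CC(C)=CCC[C@](C)(O)C1CO1 | intermediate
3 | triethyl{[(3S)-1,2-epoxy-3,7-dimethyloct-6-en-3-yl]oxy}silane | CC(C)=CCC[C@](C)(O[Si](CC)(CC)CC)C1CO1 | intermediate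
4 | (3S)-3,7-dimethyl-3-(triethylsilyloxy)oct-6-ene-1,2-diol (not isolated) | CC(C)=CCC[C@](C)(O[Si](CC)(CC)CC)C(O)CO | intermediate
5 | (2S)-2,6-dimethyl-2-(triethylsilyloxy)hept-5-enal | O=C[C@@](C)(O[Si](CC)(CC)CC)CCC=C(C)C | intermediate
6 | pent-4-yn-1-ol | C#CCCCO | starting material
7 | 4-iodopent-4-en-1-ol | C=C(I)CCCO | intermediate
8 | 4-iodopent-4-enal | C=C(I)CCC=O | intermediate
9 | isopropenylmagnesium bromide | CC(=C)[Mg]Br | starting material
10 | rac-6-iodo-2-methylhepta-1,6-dien-3-ol | C=C(C)C(O)CCC(I)=C | intermediate
11 | 2-methoxypropene | COC(C)=C | starting material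
12 | 6-iodo-3-[(2-methoxypropan-2-yl)oxy]-2-methylhepta-1,6-diene (not isolated) | C=C(C)C(OC(C)(C)OC)CCC(I)=C | intermediate
13 | 6-iodo-2-methyl-3-(prop-1-en-2-yloxy)hepta-1,6-diene (not isolated) | C=C(C)C(OC(C)=C)CCC(I)=C | intermediate
14 | (5E)-9-iodo-5-methyldeca-5,9-dien-2-one | CC(=O)CC/C(C)=C/CCC(I)=C | intermediate
15 | triethyl phosphonoacetate | CCOC(=O)CP(=O)(OCC)OCC | starting material
16 | ethyl (2E,6E)-10-iodo-3,6-dimethylundeca-2,6,10-trienoate | CCOC(=O)/C=C(\C)CC/C(C)=C/CCC(I)=C | intermediate
17 | ethyl (2E)-5-[(2S,3S)-3-(3-iodobut-3-en-1-yl)-2-methyloxiran-2-yl]-3-methylpent-2-enoate | CCOC(=O)/C=C(\C)CC[C@]1(C)O[C@H]1CCC(I)=C | intermediate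
18 | lithium dienolate of 17, deprotonated at C2 (not isolated) | [Li]OC(OCC)=CC(=C)CC[C@]1(C)O[C@H]1CCC(I)=C | intermediate
19 | 1-ethoxy-3-{2-[(2S,3S)-3-(3-iodobut-3-en-1-yl)-2-methyloxiran-2-yl]ethyl}-1-(trimethylsilyloxy)buta-1,3-diene | C=C(CC[C@]1(C)O[C@H]1CCC(I)=C)C=C(OCC)O[Si](C)(C)C | intermediate
20 | copper alkoxide of ethyl (2Z,5R,6S)-5-hydroxy-3-{2-[(2S,3S)-3-(3-iodobut-3-en-1-yl)-2-methyloxiran-2-yl]ethyl}-6,10-dimethyl-6-(triethylsilyloxy)undeca-2,9-dienoate (bisphosphine on copper not drawn; not isolated) | CCOC(=O)/C=C(\C[C@@H](O[Cu])[C@@](C)(O[Si](CC)(CC)CC)CCC=C(C)C)CC[C@]1(C)O[C@H]1CCC(I)=C | intermediate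
21 | (6R)-4-{2-[(2S,3S)-3-(3-iodobut-3-en-1-yl)-2-methyloxiran-2-yl]ethyl}-6-[(2S)-6-methyl-2-(triethylsilyloxy)hept-5-en-2-yl]-5,6-dihydro-2H-pyran-2-one | O=C1C=C(CC[C@]2(C)O[C@H]2CCC(I)=C)C[C@@H](O1)[C@@](C)(O[Si](CC)(CC)CC)CCC=C(C)C | intermediate
22 | copper enolate of lactone 23 (not isolated) | [Cu]OC1=C[C@H](CC[C@]2(C)O[C@H]2CCC(I)=C)C[C@@H](O1)[C@@](C)(O[Si](CC)(CC)CC)CCC=C(C)C | intermediate
23 | (4R,6R)-4-{2-[(2S,3S)-3-(3-iodobut-3-en-1-yl)-2-methyloxiran-2-yl]ethyl}-6-[(2S)-6-methyl-2-(triethylsilyloxy)hept-5-en-2-yl]oxan-2-one | O=C1C[C@H](CC[C@]2(C)O[C@H]2CCC(I)=C)C[C@@H](O1)[C@@](C)(O[Si](CC)(CC)CC)CCC=C(C)C | intermediate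
24 | lithium enolate of lactone 23 (not isolated) | [Li]OC1=C[C@H](CC[C@]2(C)O[C@H]2CCC(I)=C)C[C@@H](O1)[C@@](C)(O[Si](CC)(CC)CC)CCC=C(C)C | intermediate
25 | (3S,4R,6R)-4-{2-[(2S,3S)-3-(3-iodobut-3-en-1-yl)-2-methyloxiran-2-yl]ethyl}-3-methyl-6-[(2S)-6-methyl-2-(triethylsilyloxy)hept-5-en-2-yl]oxan-2-one | O=C1[C@@H](C)[C@H](CC[C@]2(C)O[C@H]2CCC(I)=C)C[C@@H](O1)[C@@](C)(O[Si](CC)(CC)CC)CCC=C(C)C | intermediate
26 | 7,8-diol of 25 (prenyl alkene dihydroxylated; not isolated) | O=C1[C@@H](C)[C@H](CC[C@]2(C)O[C@H]2CCC(I)=C)C[C@@H](O1)[C@@](C)(O[Si](CC)(CC)CC)CCC(O)C(C)(C)O | intermediate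
27 | (4S)-4-[(2R,4R,5S)-4-{2-[(2S,3S)-3-(3-iodobut-3-en-1-yl)-2-methyloxiran-2-yl]ethyl}-5-methyl-6-oxooxan-2-yl]-4-(triethylsilyloxy)pentanal | O=C1[C@@H](C)[C@H](CC[C@]2(C)O[C@H]2CCC(I)=C)C[C@@H](O1)[C@@](C)(O[Si](CC)(CC)CC)CCC=O | intermediate
28 | trivalent alkenylchromium dichloride derived from 27 (C8–Cr in place of C8–I; not isolated) | O=C1[C@@H](C)[C@H](CC[C@]2(C)O[C@H]2CCC([Cr](Cl)Cl)=C)C[C@@H](O1)[C@@](C)(O[Si](CC)(CC)CC)CCC=O | intermediate
29 | (1R,3R,4S,11S,12S,15S)-11,12-epoxy-7-hydroxy-4-(triethylsilyloxy)cembr-8(19)-en-16,3-olide (C7 epimers) | C=C1CC[C@@H]2O[C@@]2(C)CC[C@@H]2C[C@@H](OC(=O)[C@H]2C)[C@@](C)(O[Si](CC)(CC)CC)CCC1O | intermediate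
30 | (1R,3R,4S,11S,12S,15S)-11,12-epoxy-7-oxo-4-(triethylsilyloxy)cembr-8(19)-en-16,3-olide | C=C1CC[C@@H]2O[C@@]2(C)CC[C@@H]2C[C@@H](OC(=O)[C@H]2C)[C@@](C)(O[Si](CC)(CC)CC)CCC1=O | intermediate
31 | (1R,3R,4S,7S,11S,12S,15S)-11,12-epoxy-7-hydroxy-4-(triethylsilyloxy)cembr-8(19)-en-16,3-olide | C=C1CC[C@@H]2O[C@@]2(C)CC[C@@H]2C[C@@H](OC(=O)[C@H]2C)[C@@](C)(O[Si](CC)(CC)CC)CC[C@@H]1O | intermediate
32 | 2,3-dimethylbut-2-ene | CC(C)=C(C)C | starting material
33 | 2-methoxyprop-2-yl hydroperoxide | COC(C)(C)OO | intermediate
34 | 7-O-methanesulfonate of 31, (7S) (not isolated) | C=C1CC[C@@H]2O[C@@]2(C)CC[C@@H]2C[C@@H](OC(=O)[C@H]2C)[C@@](C)(O[Si](CC)(CC)CC)CC[C@@H]1OS(C)(=O)=O | intermediate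
35 | (1R,3R,4S,7R,11S,12S,15S)-11,12-epoxy-7-[(2-methoxypropan-2-yl)peroxy]-4-(triethylsilyloxy)cembr-8(19)-en-16,3-olide | C=C1CC[C@@H]2O[C@@]2(C)CC[C@@H]2C[C@@H](OC(=O)[C@H]2C)[C@@](C)(O[Si](CC)(CC)CC)CC[C@H]1OOC(C)(C)OC | intermediate
36 | (1R,3R,4S,7R,11S,12S,15S)-11,12-epoxy-7-hydroperoxy-4-(triethylsilyloxy)cembr-8(19)-en-16,3-olide | C=C1CC[C@@H]2O[C@@]2(C)CC[C@@H]2C[C@@H](OC(=O)[C@H]2C)[C@@](C)(O[Si](CC)(CC)CC)CC[C@H]1OO | intermediate
37 | (1R,3R,4S,7R,11S,12S,15S)-11,12-epoxy-7-hydroperoxy-4-hydroxycembr-8(19)-en-16,3-olide (CNP0319766.1) | C=C1CC[C@@H]2O[C@@]2(C)CC[C@@H]2C[C@@H](OC(=O)[C@H]2C)[C@@](C)(O)CC[C@H]1OO | target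

## Step count and least certain steps

Total: 21 steps. Longest linear sequence: 17 steps (steps 4–17 and 19–21, from pent-4-yn-1-ol); steps 1–3 and step 18 are side branches.

**Step 11 (key step).** Three things may go wrong. Facial selection at C3 may be poor, because methyl and methylene on C4 differ little and the ligand's influence on a hindered aliphatic aldehyde is untested. Part of the dienolate may react through the s-trans rotamer, which gives a silylated (2E)-adduct that cannot lactonise. Addition to the neopentyl-type aldehyde may be slow enough for silyl transfer to compete.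
The fallback sets out from ester 17 and aldehyde 5. Ester 17 is deprotonated with LiN(i-Pr)2 in THF/DMPU at −78 °C to lithium dienolate 18, 5 is added and the mixture is warmed to −20 °C. Kinetic α-adducts revert, while the γ-adduct, the lithium (2Z)-aldolate F1, closes onto the ester with loss of ethoxide and returns to the route at lactone 21. The metal dienolate keeps the C2/C16 cis geometry fixed by the syn deprotonation, so ring closure no longer depends on a rotamer. Facial selectivity then rests on the Felkin–Anh bias alone, and the C3 epimer is removed by chromatography.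

**Step 19.** Substitution at the secondary, 2-substituted allylic C7 may be overtaken by elimination to the diene, by SN2′ attack at C19, by reversible attack of the peroxide anion on the lactone, or by base-induced Kornblum–DeLaMare fragmentation of the product.
The fallback sets out from alcohol 29 (either C7 epimer). Mitsunobu reaction with 2-nitrobenzenesulfonylhydrazide (PPh3, diethyl azodicarboxylate, −30 °C) gives the N-allyl sulfonylhydrazine F2, which loses sulfinic acid on warming to the allylic diazene F3. Sigmatropic loss of N2 transposes the alkene and gives the (7E)-C7=C8 macrocycle with a C19 methyl group, F4. Schenck ene reaction (O2, tetraphenylporphyrin, hν, CH2Cl2, 0 °C) then places oxygen on C7 with return of the double bond to C8=C19, rejoining the route at hydroperoxide 36 before step 21. This trades the substitution problem for the regio- and face selectivity of the ene step.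

**Step 15.** Oligomerisation may compete with closure of the 14-membered ring, and the chromium chloride Lewis acid may open the trisubstituted epoxide during the long addition time.
The fallback sets out from aldehyde 27. NaClO2/NaH2PO4/2-methylbut-2-ene gives the seco acid F5. Me3SnSnMe3 with Pd(PPh3)4 exchanges iodine for tin to give the alkenylstannane acid F6. 1-Chloro-N,N,2-trimethylprop-1-en-1-amine converts this under neutral conditions into the acid chloride F7. Intramolecular acylation of the alkenylstannane (Stille type, Pd2(dba)3/tri(2-furyl)phosphine, high dilution) closes the ring directly to enone 30, and the route continues with step 17.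

**Step 12.** The hindered β,β-disubstituted enoate may be reduced slowly, so that hydrodeiodination of the C8–I bond competes, and face selectivity may be incomplete.
The fallback sets out from lactone 21 and moves the reduction behind the ring closure, where no C–I bond remains. OsO4/NaIO4 cleavage gives the unsaturated seco-aldehyde F8. CrCl2/NiCl2 closure gives the macrocyclic allylic alcohol F9, which still holds the C1=C15 lactone. The same CuH system then gives the saturated, C15-unsubstituted lactone alcohol F10. Alkoxide–enolate dianion formation with LiN(SiMe3)2 (2.2 equiv) and C-methylation with iodomethane at −78 °C rejoin the route at alcohol 29.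

## Further compounds

F1 | step 11 | lithium alkoxide of ethyl (2Z,5R,6S)-5-hydroxy-3-{2-[(2S,3S)-3-(3-iodobut-3-en-1-yl)-2-methyloxiran-2-yl]ethyl}-6,10-dimethyl-6-(triethylsilyloxy)undeca-2,9-dienoate | CCOC(=O)/C=C(\C[C@@H](O[Li])[C@@](C)(O[Si](CC)(CC)CC)CCC=C(C)C)CC[C@]1(C)O[C@H]1CCC(I)=C
F2 | step 19 | N-(cembranolid-7-yl)-2-nitrobenzenesulfonohydrazide derived from 29 (C7–N in place of C7–O) | C=C1CC[C@@H]2O[C@@]2(C)CC[C@@H]2C[C@@H](OC(=O)[C@H]2C)[C@@](C)(O[Si](CC)(CC)CC)CCC1N(N)S(=O)(=O)c1ccccc1[N+](=O)[O-]
F3 | step 19 | allylic monoalkyl diazene derived from F2 | C=C1CC[C@@H]2O[C@@]2(C)CC[C@@H]2C[C@@H](OC(=O)[C@H]2C)[C@@](C)(O[Si](CC)(CC)CC)CCC1N=N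
F4 | step 19 | (1R,3R,4S,7E,11S,12S,15S)-11,12-epoxy-4-(triethylsilyloxy)cembr-7-en-16,3-olide | C/C1=C\CC[C@](C)(O[Si](CC)(CC)CC)[C@H]2C[C@@H](CC[C@]3(C)O[C@H]3CC1)[C@H](C)C(=O)O2
F5 | step 15 | (4S)-4-[(2R,4R,5S)-4-{2-[(2S,3S)-3-(3-iodobut-3-en-1-yl)-2-methyloxiran-2-yl]ethyl}-5-methyl-6-oxooxan-2-yl]-4-(triethylsilyloxy)pentanoic acid | O=C1[C@@H](C)[C@H](CC[C@]2(C)O[C@H]2CCC(I)=C)C[C@@H](O1)[C@@](C)(O[Si](CC)(CC)CC)CCC(=O)O
F6 | step 15 | trimethylstannyl analogue of F5 (C8–SnMe3 in place of C8–I) | O=C1[C@@H](C)[C@H](CC[C@]2(C)O[C@H]2CCC([Sn](C)(C)C)=C)C[C@@H](O1)[C@@](C)(O[Si](CC)(CC)CC)CCC(=O)O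
F7 | step 15 | acid chloride of F6 | O=C1[C@@H](C)[C@H](CC[C@]2(C)O[C@H]2CCC([Sn](C)(C)C)=C)C[C@@H](O1)[C@@](C)(O[Si](CC)(CC)CC)CCC(=O)Cl
F8 | step 12 | (4S)-4-[(2R)-4-{2-[(2S,3S)-3-(3-iodobut-3-en-1-yl)-2-methyloxiran-2-yl]ethyl}-6-oxo-3,6-dihydro-2H-pyran-2-yl]-4-(triethylsilyloxy)pentanal | O=C1C=C(CC[C@]2(C)O[C@H]2CCC(I)=C)C[C@@H](O1)[C@@](C)(O[Si](CC)(CC)CC)CCC=O
F9 | step 12 | (3R,4S,11S,12S)-11,12-epoxy-7-hydroxy-4-(triethylsilyloxy)-17-norcembra-1(15),8(19)-dien-16,3-olide (C7 epimers) | C=C1CC[C@@H]2O[C@@]2(C)CCC2=CC(=O)O[C@H](C2)[C@@](C)(O[Si](CC)(CC)CC)CCC1O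
F10 | step 12 | (1R,3R,4S,11S,12S)-11,12-epoxy-7-hydroxy-4-(triethylsilyloxy)-17-norcembr-8(19)-en-16,3-olide (C7 epimers) | C=C1CC[C@@H]2O[C@@]2(C)CC[C@@H]2C[C@@H](OC(=O)C2)[C@@](C)(O[Si](CC)(CC)CC)CCC1O
A1 | alternative 1 | 16-membered allyl enol carbonate (C4 enol oxygen linked through a carbonate to C6; C3 p-methoxybenzyl ether; C16 methyl ester) | C=C1OC(=O)OC/C=C(\C)CC[C@@H]2O[C@@]2(C)CC[C@H](C[C@H]1OCc3ccc(OC)cc3)[C@H](C)C(=O)OC
A2 | alternative 1 | 14-membered C4 ketone with C3 p-methoxybenzyl ether | C1/C=C(\C)CC[C@@H]2O[C@@]2(C)CC[C@H](C[C@@H](OCc3ccc(OC)cc3)C(=O)C1)[C@H](C)C(=O)OC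
A3 | alternative 2 | (2E,6E,10E)-2,6,10-trimethyldodeca-2,6,10-triene-1,12-diol | OC/C=C(\C)CC/C=C(\C)CC/C=C(\C)CO
A4 | alternative 2 | bis-epoxy diol (3S,4S,11S,12S in target numbering) | OC[C@@H]1O[C@@]1(C)CC/C=C(\C)CC[C@@H]1O[C@@]1(C)CO
A5 | alternative 3 | macrocyclic C3 bromoacetal with C1=C14 and C7=C8 alkenes and C4 triethylsilyl ether | C1/C=C(\C)CC[C@@H]2O[C@@]2(C)C/C=C/C[C@@H](OC(OCC)C(C)Br)[C@@](C)(O[Si](CC)(CC)CC)C1
A6 | alternative 3 | bicyclic ethyl lactol acetal with C1 and C15 set (acetal carbon undefined) | C1/C=C(\C)CC[C@@H]2O[C@@]2(C)CC[C@@H]2C[C@@H](OC(OCC)[C@H]2C)[C@@](C)(O[Si](CC)(CC)CC)C1
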